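Starting material cannot vanish, yet in the epsilon run at 0.125 d target and starting material together leave 16.2% of the charge unaccounted for. An unseen form must be growing, and it is taken to grow from target by a first-order step.

| flask | starting material | reagent | second substrate | remark | time |
|---|---|---|---|---|---|
| epsilon | 0.10 M | 0.12 M | 0.25 M | run made earlier |  |
| zeta | 0.10 M | 0.12 M | 1 M | run made earlier |  |
| delta | 0.10 M | 0.18 M | 0.50 M | run made earlier |  |
| flask | 0.10 M | 0.120 M | 0.500 M |  | 6.0 d |

- epsilon (time / d: target / %, starting material / %): 0.0417: 27.9, 68.5; 0.125: 35.7, 48.1; 0.333: 21.9, 37.3; 0.833: 9.7, 20.8; 2.08: 6.2, 9.7; 5.00: 2.7, 8.3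
- zeta (time / d: target / %, starting material / %): 0.0417: 24.6, 74.3; 0.125: 30.3, 58.0; 0.333: 20.5, 43.1; 0.833: 10.3, 27.0; 2.08: 4.4, 14.4; 5.00: 5.2, 12.1
- delta (time / d: target / %, starting material / %): 0.0417: 37.1, 58.3; 0.167: 38.8, 34.6; 0.500: 17.8, 18.7; 1.67: 4.4, 5.2; 5.00: 4.4, 4.2

(each reading ± 1 percentage point)

* when, up to 6.0 d, the flask holds most target
* the amount of target, in percent of the starting material charged, at that time



In the epsilon run target averaged 25.8% up to 0.125 d. So the gap gives a loss half-life of 0.138 d: the time in which target, unfed, halves.

The second way is the fall of target itself. In the epsilon run, from 0.125 d to 0.333 d, that fall gives 0.295 d, longer than the first value. The fall cheats. Over that stretch starting material drops 11 percentage points into target, so target loses 25 points, more than its fall of 14 points shows.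

Target tops where feed equals loss. The balance level, the steady-state value of target, is therefore the feed per day times the loss half-life over ln(2). The reckoning made here takes the flask as the mean of epsilon and zeta, since its second substrate lies midway between theirs on a logarithmic scale. The level is 43.9% before 0.125 d and 12.3% after it, while mean target there is 33.0%. Logarithmic interpolation puts the crossing at 0.116 d.

The forecast differs: 0.13 d and 34.5%, later and higher. Its ground for the height is this: “The peak is sparsely sampled, so it may lie a little above the interpolated reading”.

The flask tops at 0.103 d with 33.1%, so the forecast's time is too late by a factor of 1.26, while its amount is within tolerance.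

    starting material + reagent ⇌ target (K = 17.0 M⁻¹, k = 0.00150 M⁻¹ s⁻¹)
    second substrate + reagent ⇌ second product (K = 0.730 M⁻¹, k = 0.00220 M⁻¹ s⁻¹)
    target ⇌ isomer of the product (K = 25.0, k = 5.20 × 10⁻⁵ s⁻¹)

The unseen form is the isomer of the product, and the forward half-life of target to isomer of the product, 0.15 d, is short against 6.0 d. Counted in the loss half-life, the top of the flask comes after 0.746 half-lives and the end after 43.5, when the flask holds 87.0% isomer of the product and 3.49% target, a ratio of 24.9. The neighbouring flask with 0.40 M starting material ends after the same count with 28.5% and 1.14%, a ratio of 25.0.

The numbers in the tables were computed for substances that don't exist, noise included.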